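Take the flasks below, alike but for temperature, and ask which holds the most target when the time is up.

| flask | substrate | reagent | capture agent | temperature | time |
|---|---|---|---|---|---|
| oak | 20 mM | 20.0 mM | 20.0 mM | 5 °C | 4.0 h |
| ash | 20 mM | 20.0 mM | 20.0 mM | −10 °C | 4.0 h |
| elm | 20 mM | 20.0 mM | 20.0 mM | −40 °C | 4.0 h |
| larch | 20 mM | 20.0 mM | 20.0 mM | −25 °C | 4.0 h |

1. the flask with the highest amount of target, in percent of the substrate charged ("all alike" if they lie within 1.5 percentage points) (oak / ash / elm / larch / all alike)
2. final target, as a percentage of the substrate charged, in oak
3. final target, as a percentage of the substrate charged, in ash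
4. final target, as a percentage of the substrate charged, in elm
5. final target, as a percentage of the substrate charged, in larch

    substrate ⇌ intermediate A (K1 = 0.51, k1 = 0.31 min⁻¹, Ea1 = 85.0 kJ mol⁻¹, ΔH1 = −11.0 kJ mol⁻¹)
    substrate + reagent → intermediate B (k2 = 2.6 M⁻¹ min⁻¹, Ea2 = 43.0 kJ mol⁻¹)
    reagent + intermediate A → intermediate C (k3 = 0.75 M⁻¹ min⁻¹, Ea3 = 55.0 kJ mol⁻¹)
    intermediate B → target (k4 = 0.077 min⁻¹, Ea4 = 77.0 kJ mol⁻¹)
    intermediate C ⇌ intermediate B (K5 = 0.27, k5 = 0.18 min⁻¹, Ea5 = 79.0 kJ mol⁻¹, ΔH5 = −21.0 kJ mol⁻¹)
    capture agent + intermediate A → trapped intermediate (k6 = 12 M⁻¹ min⁻¹, Ea6 = 45.0 kJ mol⁻¹)
    (constants at 5 °C)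

- at 5 °C the constants are as listed, elsewhere as the activation energies and enthalpies make them

Two of us argued over this. I held the route view. Substrate leaves either directly with reagent, toward intermediate B, or by opening to intermediate A, which may return, be captured or take reagent to intermediate C. At the charge in oak that last exit runs at 0.0625 of capture, so I drop it from the reckoning. Taking intermediate A as steady, both remaining exits are first order in c(substrate), so dividing one flow by the other removes c(substrate) and time. That quotient, direct flow over flow lost through capture, is the route ratio, a selectivity factor.

It equals the direct rate constant times c(reagent), over the opening rate constant, times one plus the return rate over the capture rate. From elm to oak the opening step speeds up by 1200, and any other constant moves by that factor raised to its energy over the opening step's.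

Return over capture is 2.53 in oak but 0.0359 in elm. So the route ratio at the charge is 0.593 in oak and 5.78 in elm. At the charge, that reckons 85.3% of departing substrate toward intermediate B in elm, and 37.2% in oak. I backed the cold.

My colleague held the clock view: the last step, intermediate B to target, is the rate-limiting step, so count its time constants. Elm gets 0.0299, leaving out its exchange with intermediate C, whose half-life of 28.5 h is longer than the time allowed. Oak gets 3.93, counting the part of that pair standing as intermediate B.

Joining the two views, I reckon 36.5% for oak.

The forecast sided with the clock: oak highest, with 42% there, 24% in ash, 5% in larch and 0.4% in elm. Its oak figure stands above mine. Its ground is that the slow step, “further held back by B parking in C, collapses on cooling”.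

The simulation gives the clock the win: oak holds 40.2%, ash 23.5%, larch 7.09% and elm 0.405%. The route view has its region in long holding: after 40.0 h, ash holds 44.5%, more than oak's 41.4%.

Taking the temperature dependence off the last step shrinks the oak-minus-elm gap from 40 percentage points to −0.15 points; that is one part of what temperature does. The time allowed is another part of elm's low figure: set beside a tenfold time, elm goes from 0.405% to 12.2%, which is 12% of what is missing. In elm at 4.00 h, intermediate B, intermediate C and target together, over intermediate A and trapped intermediate, read 5.00. That lies below 5.78 and above 4.33, the value with reagent at 75% of its charge.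

Elm charged with 80 mM of reagent scales the route ratio to 23.1 at the charge, and 19.2 with reagent at 83% of its charge. That flask reads 21.8, with 66.4% standing as intermediate B and 1.25% as target.

The numbers of this flask are invented; what happens was integrated by code.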